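**Retrosynthetic overview**
1. Labels: ring A (trioxygenated benzene), ring B (pyranone), ring C (furan), ring D (phenol ring), ring E (dimethylpyran). Coumarin numbering O1, C2(=O), C3, C4, C4a, C5 to C8, C8a is used for rings A and B, and primed locants for ring D.
2. Endgame: the target comes from its ring E chromene by hydrogenation. Ring C comes from a dehydrogenative O2'–C4 closure of a 3-(2,4-dihydroxyphenyl)coumarin.
3. Key disconnection: that tetracycle is cut in one stroke at C3=C4 (Knoevenagel), O1–C2 (lactone exchange) and C6–CH of ring E (propargyl Claisen/oxa-6π cascade at the alkyne oxidation level). This leads back to a monocyclic salicylaldehyde bearing an O5–C(CH3)2–C≡CH ether and to 6-hydroxybenzofuran-2(3H)-one, whose five-membered lactone is a temporary ring that delivers C2 and C3 and masks O2'.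
4. Enabling feature: in ring A, O5 sits between the ring-fusion carbon C4a (blocked by C4, unable to rearomatize) and C6–H, which is ortho to O5 and O7 and para to O1. The quaternary C(CH3)2 of ring E hangs on O5, so the terminal alkyne carbon can bond only to C6. The same tert-alkyl ether tells the two homotopic ortho-hydroxyls apart, so only the C8a hydroxyl can become O1.
5. Ring order: A and D are bought, B and then E form in the key flask, and C follows. The aldehyde comes from 2,4,6-trihydroxybenzaldehyde in two etherifications, the lactone from 2,4-dimethoxyphenylacetic acid in one step.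

Key step: step 4

Remark: the target has no stereocentre and no configurable double bond, so no stereocontrol is needed. The three starting materials are taken as commercial.

**Step 1**
Reactants: 1 2,4,6-trihydroxybenzaldehyde
Product: 2 2,6-dihydroxy-4-methoxybenzaldehyde
Conditions: MeI (1.0 equiv), K2CO3 (1.0 equiv), acetone, 23 °C
Reagents that add atoms: iodomethane, CI
Why: Williamson methylation: the 4-hydroxyl is para to the formyl group, free of the intramolecular hydrogen bond and therefore the most acidic and least hindered site, so one equivalent of base and MeI should etherify it alone.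

**Step 2**
Reactants: 2 2,6-dihydroxy-4-methoxybenzaldehyde; 3 3-chloro-3-methylbut-1-yne
Product: 4 2-hydroxy-4-methoxy-6-[(2-methylbut-3-yn-2-yl)oxy]benzaldehyde
Conditions: K2CO3, KI (cat.), CuI (cat.), DMF, 60 °C
Reagents that add atoms: none
Why: Copper-catalysed propargylic etherification (Williamson type): the copper acetylide of 3 ionizes to an allenylidene-like electrophile that the phenoxide captures at the tertiary carbon, and since the two hydroxyls of 2 are homotopic and the survivor is locked in a hydrogen bond to the formyl oxygen next to a bulky ether, the reaction should stop at the monoether.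

**Step 3**
Reactants: 5 2,4-dimethoxyphenylacetic acid
Product: 6 6-hydroxybenzofuran-2(3H)-one
Conditions: 48% aq. HBr, AcOH, reflux
Reagents that add atoms: none
Why: Acidic aryl methyl ether cleavage (SN2 attack of bromide on the protonated ethers) frees both phenols, and the ortho-hydroxyphenylacetic acid should lactonize spontaneously in the hot acid to the five-membered aryl lactone.

**Step 4**
Reactants: 4 2-hydroxy-4-methoxy-6-[(2-methylbut-3-yn-2-yl)oxy]benzaldehyde; 6 6-hydroxybenzofuran-2(3H)-one
Product: 11 9-(2,4-dihydroxyphenyl)-5-methoxy-2,2-dimethyl-2H,8H-pyrano[2,3-f]chromen-8-one (the 3-arylcoumarin whose C5–O and C6 carry the 2,2-dimethyl-2H-pyran ring E), via arylidene lactone 7 (not isolated), via coumarin propargyl ether 8 (not isolated), via allenylphenol 9 (not isolated), via quinone methide 10 (not isolated)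
Conditions: Et3N (1 equiv), PhNEt2, 80 °C; then 180 °C, Et3N distilled off, Ar, one flask
Reagents that add atoms: none
Why: Et3N enolizes lactone 6, whose C3 condenses with the formyl group of 4 (Knoevenagel condensation) to arylidene lactone 7; the only free ortho-hydroxyl of ring A then attacks the activated aryl lactone carbonyl and expels the ring D phenoxide (lactone exchange, 6-exo-trig addition–elimination), which closes ring B and gives 8. At 180 °C the aryl propargyl ether of 8 undergoes an aromatic propargyl Claisen [3,3] shift through a six-membered transition state in which the terminal alkyne carbon bonds to C6, tautomerization gives allenylphenol 9, a [1,5]-hydrogen shift gives quinone methide 10, and its thermal six-electron oxa-electrocyclization restores the O5–C(CH3)2 bond, so that the net change from 8 to 11 is the new C6–CH bond and ring E. The closest known reaction types are the amine-mediated condensation of salicylaldehydes with benzofuran-2(3H)-ones to 3-(2-hydroxyaryl)coumarins, the thermal conversion of aryl 1,1-dimethylpropargyl ethers into 2,2-dimethyl-2H-chromenes, and one-flask olefination/Claisen/lactonization sequences of allyloxy-salicylaldehydes in hot N,N-diethylaniline. Site selectivity is secured by the substrate: O5 is alkylated, so only the C8a hydroxyl can lactonize, and of the two positions ortho to O5 the ring-fusion carbon C4a is quaternary, so only C6–H can rearomatize, while C8 is out of reach of the tether. No stereocentre is formed, the E/Z mixture of 7 should converge because the isomers interconvert by reversible conjugate addition, and the geminal methyl groups lower the barrier of the [3,3] shift. Distilling off Et3N before the hot stage keeps the phenoxide concentration low, which should suppress attack of O5 on the central allene carbon of 9.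

**Step 5**
Reactants: 11 9-(2,4-dihydroxyphenyl)-5-methoxy-2,2-dimethyl-2H,8H-pyrano[2,3-f]chromen-8-one
Product: 12 chromene-level coumestan (the target with a C=C bond in place of the CH2–CH2 unit of ring E; ring C closed between O2' and C4)
Conditions: DDQ (1.1 equiv), 1,4-dioxane, 23 to 60 °C
Reagents that add atoms: none
Why: Dehydrogenative cyclization of a 2'-hydroxy-3-arylcoumarin: DDQ oxidizes the 4'-hydroxyphenyl–C3=C4 unit to an extended quinone methide cation that is electrophilic at C4, O2' adds in a five-membered closure and loss of H4 aromatizes furan ring C, while ring E at the chromene level offers no abstractable hydride.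

**Step 6**
Reactants: 12 chromene-level coumestan
Product: 13 target CNP0304440.0 (9-hydroxy-3-methoxycoumestan in coumestan numbering, with a 2,2-dimethyl-3,4-dihydro-2H-pyran ring whose O sits on C1 and whose CH2 sits on C2)
Conditions: H2 (1 atm), Pd/C, THF–MeOH, 23 °C
Reagents that add atoms: none
Why: Heterogeneous catalytic hydrogenation saturates the only non-aromatic C=C bond, the cis-disubstituted styrene-type bond of ring E, whereas the former C3=C4 bond is now part of the aromatic furan and the lactone, aryl ethers and phenol are inert at 1 atm.

**Compound list**
1 | 2,4,6-trihydroxybenzaldehyde | O=Cc1c(O)cc(O)cc1O | starting material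
2 | 2,6-dihydroxy-4-methoxybenzaldehyde | COc1cc(O)c(C=O)c(O)c1 | intermediate
3 | 3-chloro-3-methylbut-1-yne | C#CC(C)(C)Cl | starting material
4 | 2-hydroxy-4-methoxy-6-[(2-methylbut-3-yn-2-yl)oxy]benzaldehyde | COc1cc(O)c(C=O)c(OC(C)(C)C#C)c1 | intermediate
5 | 2,4-dimethoxyphenylacetic acid | COc1ccc(CC(=O)O)c(OC)c1 | starting material
6 | 6-hydroxybenzofuran-2(3H)-one | O=C1Cc2ccc(O)cc2O1 | intermediate
7 | 6-hydroxy-3-{2-hydroxy-4-methoxy-6-[(2-methylbut-3-yn-2-yl)oxy]benzylidene}benzofuran-2(3H)-one (equilibrating E/Z mixture) | COc1cc(O)c(C=C2C(=O)Oc3cc(O)ccc23)c(OC(C)(C)C#C)c1 | intermediate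
8 | 3-(2,4-dihydroxyphenyl)-7-methoxy-5-[(2-methylbut-3-yn-2-yl)oxy]-2H-chromen-2-one | COc1cc2oc(=O)c(-c3ccc(O)cc3O)cc2c(OC(C)(C)C#C)c1 | intermediate
9 | 3-(2,4-dihydroxyphenyl)-5-hydroxy-7-methoxy-6-(3-methylbuta-1,2-dien-1-yl)-2H-chromen-2-one | COc1cc2oc(=O)c(-c3ccc(O)cc3O)cc2c(O)c1C=C=C(C)C | intermediate
10 | (6Z)-3-(2,4-dihydroxyphenyl)-7-methoxy-6-(3-methylbut-2-en-1-ylidene)-2H-chromene-2,5(6H)-dione | COC1=CC2=C(C=C(c3ccc(O)cc3O)C(=O)O2)C(=O)/C1=C\C=C(C)C | intermediate
11 | 9-(2,4-dihydroxyphenyl)-5-methoxy-2,2-dimethyl-2H,8H-pyrano[2,3-f]chromen-8-one | COc1cc2oc(=O)c(-c3ccc(O)cc3O)cc2c2c1C=CC(C)(C)O2 | intermediate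
12 | chromene-level coumestan (3,4-didehydro ring E analogue of the target) | COc1cc2oc(=O)c3c4ccc(O)cc4oc3c2c2c1C=CC(C)(C)O2 | intermediate
13 | CNP0304440.0 | COc1cc2oc(=O)c3c4ccc(O)cc4oc3c2c2c1CCC(C)(C)O2 | target

**Totals**
Total step count: 6. Longest linear sequence: 5 steps (steps 1, 2, 4, 5, 6).

**Steps most likely to fail**

Step 4.
- Risk: the hindered, electron-rich formyl group may condense so slowly that self-condensation of the lactone takes over. In the hot stage, residual base may also steer the phenoxide onto the allene instead of the hydrogen shift.
- Fallback: it sets out from 4 and closes ring E first, without heat or base. A 6-endo-dig hydroarylation catalysed by monovalent gold (Ph3PAuNTf2, CH2Cl2, 23 °C) lets the free ring carbon between the two ether oxygens attack the gold-activated terminal alkyne carbon directly. This should give 7-hydroxy-5-methoxy-2,2-dimethyl-2H-chromene-8-carbaldehyde F1. Its formyl group is less shielded because the neighbouring oxygen is tied back in the ring. Condensation with 6 (Et3N, toluene, 80 °C) brings the material back to the route at 11.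

Step 2.
- Risk: dehydrochlorination of 3 may outrun substitution at the tertiary carbon, or etherification may run on to the second hydroxyl.
- Fallback: it sets out from 2 and activates the alcohol instead of the phenoxide. This is a Mitsunobu etherification with 2-methylbut-3-yn-2-ol (PPh3, DIAD, toluene, 0 to 23 °C) in a neutral medium, in which a hydrogen-bonded ortho-hydroxyl normally stays untouched. It comes back to the route at 4 and makes no new compound (F0).

Step 5.
- Risk: the free resorcinol ring D may be over-oxidized, phenols may couple intermolecularly, or the cationic intermediate may be captured by the reduced quinone.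
- Fallback: it sets out from 11 and inverts the order of the two redox steps.
  - Hydrogenation (H2, 1 atm, Pd/C, THF, 23 °C) should first saturate only ring E and give 9-(2,4-dihydroxyphenyl)-5-methoxy-2,2-dimethyl-3,4-dihydro-2H,8H-pyrano[2,3-f]chromen-8-one F2.
  - Ring C is then closed by reversible oxa-Michael addition of O2' to C4 and aerobic copper-catalysed dehydrogenation of the resulting lactone enolate (Cu(OAc)2 cat., 1,10-phenanthroline, air, DMSO, 100 °C). This oxidant does not abstract benzylic hydride from ring E.
  - The sequence comes back to the route at 13.

**Further compounds**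
F1 | step 4 | 7-hydroxy-5-methoxy-2,2-dimethyl-2H-chromene-8-carbaldehyde | COc1cc(O)c(C=O)c2c1C=CC(C)(C)O2
F0 | step 2 | none | none
F2 | step 5 | 9-(2,4-dihydroxyphenyl)-5-methoxy-2,2-dimethyl-3,4-dihydro-2H,8H-pyrano[2,3-f]chromen-8-one | COc1cc2oc(=O)c(-c3ccc(O)cc3O)cc2c2c1CCC(C)(C)O2
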